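**Plan**
- Retrosynthesis: remove the two silyl groups, cut the ester C–O bond at O6, take the epoxide oxygen off the C8=C9 alkene, and return the C7 carbinol to a ketone; this leaves α'-hydroxy enone 15.
- Central cut: C6–C7 and C8–C9 of the seven-membered ring B are cut together. This excises C7–C8(–CH3) as a propionyl unit and leaves ring A (cyclopentane) with a C6 aldehyde on C5 and a C10–C9 acetal arm on C1.
- Enabling feature: C7 and C8 lie between two oxygenated ring-B carbons (C6 and C9). At the enone level C7 is an acyl carbon and C8 its enol carbon, so α-lithiated ethyl propenyl ether can bond first as an acyl anion (C7 to the C6 aldehyde) and then as an enol ether (C8 to a C9 oxocarbenium ion).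
- Forward order: ring A first (conjugate addition to 3-methylcyclopentenone with enolate trapping, C6 alkylation, isopropyl addition), then ring B by the one-flask (5+2) annulation, then reduction, silylation, epoxidation, esterification and desilylation.
- Stereochemistry: C1 from a chiral copper catalyst; C5 by alkylation anti to the larger arm; C4 by addition anti to C6; C6 by 1,3-chelation from the C4 alkoxide; C7 by hydride delivery from O6; C8/C9 by epoxidation directed by O6.

Key step: step 6

**Remarks**
- Locants follow daucane numbering: C1 (quaternary, CH3), C2, C3, C4 (OH, isopropyl), C5 (ring-fusion CH), C6 (ester), C7 (OH), C8 (CH3, epoxide), C9 (epoxide), C10. Ring A is the cyclopentane, ring B the cycloheptane; α is the face of H5, β the face of the C1 methyl.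
- Assumption: acid 19 is taken as a catalogue compound (otherwise one silylation of 4-hydroxybenzoic acid).
- Assumption: 11 is used as the commercial E/Z mixture, because the enol ether geometry is erased in step 6.

**Step 1**
Reactants: 1 3-methylcyclopent-2-en-1-one; 2 (1,3-dioxolan-2-ylmethyl)magnesium bromide
Product: 4 {[(3R)-3-(1,3-dioxolan-2-ylmethyl)-3-methylcyclopent-1-en-1-yl]oxy}trimethylsilane, via bromomagnesium enolate 3 (not isolated)
Conditions: Cu(OTf)2 (cat.), chiral imidazolinium chloride (NHC precursor, cat.), Et2O/THF, −30 °C; then TMSCl, Et3N, DMPU, −30 → 23 °C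
Reagents that add atoms: chlorotrimethylsilane C[Si](C)(C)Cl
Why: Copper-catalysed asymmetric conjugate addition of a Grignard reagent to a β-substituted cyclopentenone should build quaternary C1 under ligand control (ligand enantiomer chosen for 1R), and silylation of the regiodefined magnesium enolate fixes the enol double bond toward C5.

**Step 2**
Reactants: 4 silyl enol ether; 5 benzyl chloromethyl ether
Product: 6 (2S,3R)-2-[(benzyloxy)methyl]-3-(1,3-dioxolan-2-ylmethyl)-3-methylcyclopentan-1-one
Conditions: ZnBr2 (10 mol %), CH2Cl2, 0 → 23 °C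
Reagents that add atoms: none
Why: Lewis-acid-mediated (Mukaiyama-type) alkylation of the silyl enol ether with the α-chloro ether forms C5–C6 only at carbon; the electrophile should enter anti to the bulkier dioxolanylmethyl arm (cis to CH3), but the preference between CH3 and CH2R is expected to be modest, and the epimerisable α-centre lets a minor isomer be equilibrated toward the same isomer.

**Step 3**
Reactants: 6 ketone; 7 isopropylmagnesium chloride
Product: 8 (1R,2S,3R)-2-[(benzyloxy)methyl]-3-(1,3-dioxolan-2-ylmethyl)-3-methyl-1-(propan-2-yl)cyclopentan-1-ol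
Conditions: CeCl3 (anhydrous), i-PrMgCl, THF, −78 → 0 °C; aq NH4Cl
Reagents that add atoms: none
Why: Organocerium 1,2-addition suppresses enolisation and β-elimination of the benzyloxy group, and the isopropyl group should enter anti to the adjacent C5 substituent, giving the C4 carbinol with OH cis to C6.

**Step 4**
Reactants: 8 benzyl ether
Product: 9 (1R,2S,3R)-3-(1,3-dioxolan-2-ylmethyl)-2-(hydroxymethyl)-3-methyl-1-(propan-2-yl)cyclopentan-1-ol
Conditions: H2 (1 atm), 10% Pd/C, EtOAc, 23 °C
Reagents that add atoms: none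
Why: Hydrogenolysis removes the benzyl ether while the dioxolane and the tertiary alcohol are untouched.

**Step 5**
Reactants: 9 diol
Product: 10 (1R,2R,5R)-2-(1,3-dioxolan-2-ylmethyl)-5-hydroxy-2-methyl-5-(propan-2-yl)cyclopentane-1-carbaldehyde
Conditions: TEMPO (10 mol %), PhI(OAc)2, CH2Cl2, 23 °C; used at once
Reagents that add atoms: none
Why: Oxoammonium oxidation acts only on the primary alcohol, and the α-centre C5 already sits in its more stable arrangement (CHO trans to isopropyl and to the acetal arm).

**Step 6**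
Reactants: 10 hydroxy aldehyde; 11 ethyl prop-1-enyl ether
Product: 15 (1R,4R,5S,6R)-4,6-dihydroxydauc-8-en-7-one, via lithiated enol ether 12 (not isolated), via dilithium alkoxide adduct 13 (not isolated), via ring-closed silylated enol ether 14 (not isolated)
Conditions: 11, t-BuLi, THF, −78 → −5 °C; 10, THF, −78 °C; then TMSOTf, 2,6-di-tert-butyl-4-methylpyridine, CH2Cl2, −78 → −30 °C; then 1 M HCl, THF, 0 → 23 °C
Reagents that add atoms: water O
Why: The α-lithiated enol ether 12 (a propionyl anion equivalent) adds to the aldehyde of the lithium alkoxide of 10 to form C6–C7 (13); TMSOTf then silylates both alkoxides and ionises the dioxolane to an oxocarbenium ion at C9, which is captured by enol ether carbon C8 to form C8–C9 (14 after proton loss), and aqueous acid hydrolyses the enol ether, expels the 2-hydroxyethoxy group from C9 and cleaves the TMS ethers to give enone 15. The closest known reaction types are the addition of 1-alkoxyvinyllithium reagents to aldehydes and the Lewis-acid-mediated enol ether–acetal (Mukaiyama-type) aldol cyclisation, here run in one flask. Ring B closes in a 7-(enolendo)-exo-trig mode between the trans-disposed arms of ring A, so the trans ring fusion is preset. C6 is the only new stereocentre that is kept: lithium bridges the C4 alkoxide and the aldehyde oxygen (1,3-chelate) and the nucleophile should enter from the face of H5, away from quaternary C1, which corresponds to 6R; C8 and C9 are erased on elimination. The step needs chemoselectivity (the organolithium must meet only the aldehyde) and regioselectivity in the second bond (C8, not a C6 enol, must attack C9); both are secured by keeping the ketone as a regiodefined enol ether until the base-inert acetal is ionised, with the hindered pyridine preventing protonation of the enol ether.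

**Step 7**
Reactants: 15 α'-hydroxy enone
Product: 16 (1R,4R,5S,6R,7R)-dauc-8-ene-4,6,7-triol
Conditions: Me4NBH(OAc)3, MeCN/AcOH, −30 °C
Reagents that add atoms: none
Why: Hydroxyl-directed 1,2-reduction, in which the borohydride bound to O6 should deliver hydride to the α-face of the C7 ketone and give the 6,7-trans diol (7-OH β).

**Step 8**
Reactants: 16 triol
Product: 17 (1R,4R,5S,6R,7R)-7-[(triethylsilyl)oxy]dauc-8-ene-4,6-diol
Conditions: TESCl, imidazole, CH2Cl2, −20 °C
Reagents that add atoms: chlorotriethylsilane CC[Si](Cl)(CC)CC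
Why: The allylic C7 hydroxyl is much less hindered than the C6 hydroxyl (next to C5 between two quaternary carbons) and the tertiary C4 hydroxyl, so monosilylation should occur at O7.

**Step 9**
Reactants: 17 silyl ether
Product: 18 (1R,4R,5S,6R,7S,8S,9S)-8,9-epoxy-7-[(triethylsilyl)oxy]daucane-4,6-diol
Conditions: VO(acac)2 (5 mol %), t-BuOOH, CH2Cl2, 0 °C
Reagents that add atoms: tert-butyl hydroperoxide CC(C)(C)OO
Why: Vanadium-catalysed epoxidation directed by the homoallylic C6 hydroxyl (α) should deliver oxygen to the α-face of C8=C9, the face also left open by the β-OTES group at C7 and the β-methyl at C1, setting C8 and C9.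

**Step 10**
Reactants: 18 epoxy diol; 19 4-[(tert-butyldimethylsilyl)oxy]benzoic acid
Product: 21 (1R,4R,5S,6R,7S,8S,9S)-8,9-epoxy-4-hydroxy-7-[(triethylsilyl)oxy]daucan-6-yl 4-[(tert-butyldimethylsilyl)oxy]benzoate, via mixed anhydride 20 (not isolated)
Conditions: 19, 2,4,6-trichlorobenzoyl chloride, Et3N, toluene, 23 °C; then 18, DMAP, toluene, 60 °C
Reagents that add atoms: none
Why: Yamaguchi esterification acylates the hindered secondary C6 hydroxyl through the DMAP-activated mixed anhydride, while the tertiary C4 hydroxyl stays free and the base-stable epoxide and silyl ether survive.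

**Step 11**
Reactants: 21 bis-silyl ester
Product: 22 (1R,4R,5S,6R,7S,8R,9S)-8,9-epoxy-4,7-dihydroxydaucan-6-yl 4-hydroxybenzoate
Conditions: TBAF, AcOH, THF, 0 °C
Reagents that add atoms: none
Why: Fluoride cleaves the triethylsilyl ether and the aryl silyl ether in one operation, and the acetic acid buffer should prevent 6→7 acyl migration and epoxide opening.

**Compound list**
1 | 3-methylcyclopent-2-en-1-one | CC1=CC(=O)CC1 | starting material
2 | (1,3-dioxolan-2-ylmethyl)magnesium bromide | Br[Mg]CC1OCCO1 | starting material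
3 | bromomagnesium (3R)-3-(1,3-dioxolan-2-ylmethyl)-3-methylcyclopent-1-en-1-olate | Br[Mg]OC1=C[C@@](C)(CC2OCCO2)CC1 | intermediate
4 | {[(3R)-3-(1,3-dioxolan-2-ylmethyl)-3-methylcyclopent-1-en-1-yl]oxy}trimethylsilane | C[Si](C)(C)OC1=C[C@@](C)(CC2OCCO2)CC1 | intermediate
5 | benzyl chloromethyl ether | ClCOCc1ccccc1 | starting material
6 | (2S,3R)-2-[(benzyloxy)methyl]-3-(1,3-dioxolan-2-ylmethyl)-3-methylcyclopentan-1-one | O=C1CC[C@](C)(CC2OCCO2)[C@H]1COCc1ccccc1 | intermediate
7 | isopropylmagnesium chloride | CC(C)[Mg]Cl | starting material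
8 | (1R,2S,3R)-2-[(benzyloxy)methyl]-3-(1,3-dioxolan-2-ylmethyl)-3-methyl-1-(propan-2-yl)cyclopentan-1-ol | CC(C)[C@]1(O)CC[C@](C)(CC2OCCO2)[C@H]1COCc1ccccc1 | intermediate
9 | (1R,2S,3R)-3-(1,3-dioxolan-2-ylmethyl)-2-(hydroxymethyl)-3-methyl-1-(propan-2-yl)cyclopentan-1-ol | CC(C)[C@]1(O)CC[C@](C)(CC2OCCO2)[C@H]1CO | intermediate
10 | (1R,2R,5R)-2-(1,3-dioxolan-2-ylmethyl)-5-hydroxy-2-methyl-5-(propan-2-yl)cyclopentane-1-carbaldehyde | CC(C)[C@]1(O)CC[C@](C)(CC2OCCO2)[C@H]1C=O | intermediate
11 | ethyl prop-1-enyl ether (E/Z mixture) | CC=COCC | starting material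
12 | (1-ethoxyprop-1-en-1-yl)lithium | [Li]C(OCC)=CC | intermediate
13 | dilithium dialkoxide of (1R,2S,3R)-3-(1,3-dioxolan-2-ylmethyl)-2-[(1R)-2-ethoxy-1-hydroxybut-2-en-1-yl]-3-methyl-1-(propan-2-yl)cyclopentan-1-ol | CC(C)[C@]1(O[Li])CC[C@](C)(CC2OCCO2)[C@H]1[C@@H](O[Li])C(OCC)=CC | intermediate
14 | (1R,4R,5S,6R)-7-ethoxy-4,6-bis[(trimethylsilyl)oxy]-9-{2-[(trimethylsilyl)oxy]ethoxy}dauc-7-ene (C9 epimers) | CC(C)[C@]1(O[Si](C)(C)C)CC[C@]2(C)CC(OCCO[Si](C)(C)C)C(C)=C(OCC)[C@H](O[Si](C)(C)C)[C@H]21 | intermediate
15 | (1R,4R,5S,6R)-4,6-dihydroxydauc-8-en-7-one [(1R,3aR,8R,8aS)-1,8-dihydroxy-3a,6-dimethyl-1-(propan-2-yl)-2,3,3a,4,8,8a-hexahydroazulen-7(1H)-one] | CC(C)[C@]1(O)CC[C@]2(C)CC=C(C)C(=O)[C@H](O)[C@H]21 | intermediate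
16 | (1R,4R,5S,6R,7R)-dauc-8-ene-4,6,7-triol (6,7-trans) | CC(C)[C@]1(O)CC[C@]2(C)CC=C(C)[C@@H](O)[C@H](O)[C@H]21 | intermediate
17 | (1R,4R,5S,6R,7R)-7-[(triethylsilyl)oxy]dauc-8-ene-4,6-diol | CC(C)[C@]1(O)CC[C@]2(C)CC=C(C)[C@@H](O[Si](CC)(CC)CC)[C@H](O)[C@H]21 | intermediate
18 | (1R,4R,5S,6R,7S,8S,9S)-8,9-epoxy-7-[(triethylsilyl)oxy]daucane-4,6-diol (8α,9α-epoxide) | CC(C)[C@]1(O)CC[C@]2(C)C[C@@H]3O[C@]3(C)[C@@H](O[Si](CC)(CC)CC)[C@H](O)[C@H]21 | intermediate
19 | 4-[(tert-butyldimethylsilyl)oxy]benzoic acid | CC(C)(C)[Si](C)(C)Oc1ccc(cc1)C(O)=O | starting material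
20 | 4-[(tert-butyldimethylsilyl)oxy]benzoic 2,4,6-trichlorobenzoic anhydride | CC(C)(C)[Si](C)(C)Oc1ccc(cc1)C(=O)OC(=O)c1c(Cl)cc(Cl)cc1Cl | intermediate
21 | (1R,4R,5S,6R,7S,8S,9S)-8,9-epoxy-4-hydroxy-7-[(triethylsilyl)oxy]daucan-6-yl 4-[(tert-butyldimethylsilyl)oxy]benzoate | CC(C)[C@]1(O)CC[C@]2(C)C[C@@H]3O[C@]3(C)[C@@H](O[Si](CC)(CC)CC)[C@H](OC(=O)c3ccc(O[Si](C)(C)C(C)(C)C)cc3)[C@H]21 | intermediate
22 | (1R,4R,5S,6R,7S,8R,9S)-8,9-epoxy-4,7-dihydroxydaucan-6-yl 4-hydroxybenzoate | CC(C)[C@]1(O)CC[C@]2(C)C[C@@H]3O[C@]3(C)[C@@H](O)[C@H](OC(=O)c3ccc(O)cc3)[C@H]21 | target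

**Total step count:** 11
**Longest linear sequence:** 11 steps (1 → 22)

**Steps most likely to fail**

Step 6. The α-lithiation of 11 may be incomplete, chelation control at C6 may erode, the C9 oxocarbenium ion may be diverted into oxygen capture or the enol ether may hydrolyse before ring closure, and C6 may epimerise through the enediol during the acid stage. The fallback closes ring B by olefin metathesis instead; it sets out from 10 and comes back at 16, so it also replaces step 7. Syn-selective γ-alkoxyallylboration of 10 with the (Z)-[3-(methoxymethoxy)-2-methylallyl]diisopinocampheylborane (from 3-(methoxymethoxy)-2-methylprop-1-ene, s-BuLi and (Ipc)2BOMe, Ipc enantiomer matched to the substrate) should give the 6,7-syn adduct F1, with C6 and C7 set together by the cyclic transition state. Mild aqueous acid unmasks the aldehyde F2, Ph3P=CH2 converts it into the diene F3, the second-generation Grubbs catalyst closes the C8=C9 bond to give the cycloheptene F4, and acid-catalysed methanolysis of the methoxymethyl ether returns 16.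

Step 1. Enantio-induction may be low for a five-membered enone with an acetal-bearing Grignard reagent in a THF-containing medium, and silylation of the magnesium enolate may be incomplete. The fallback reverses the roles of the two C1 substituents; it sets out from 3-ethoxycyclopent-2-en-1-one and 2 and comes back at 4. Addition of 2 gives the tertiary carbinol F5, which on mild acid work-up undergoes the Stork–Danheiser transposition to the enone F6. Copper-catalysed asymmetric conjugate addition of Me3Al (chiral phosphoramidite ligand) then delivers the methyl group to create the same quaternary centre, and the aluminium enolate F7 is silylated with TMSOTf to give 4.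

Step 7. Hydride may be delivered without direction or from the C4 oxygen (giving the 6,7-cis diol), or conjugate reduction may compete. The fallback uses reagent control; it sets out from 15 and comes back at 16. Silylation of O6 (TESCl, imidazole) gives the 6-O-triethylsilyl enone F8, Corey–Bakshi–Shibata reduction with the oxazaborolidine enantiomer matched to β-hydroxyl formation gives the 7β-alcohol F9, and buffered TBAF returns 16.

**Further compounds**
F1 | step 6 | 6,7-syn allylboration adduct of 10 (6-OH, 7-OCH2OCH3, isopropenyl terminus) | CC(C)[C@]1(O)CC[C@](C)(CC2OCCO2)[C@H]1[C@@H](O)[C@H](OCOC)C(C)=C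
F2 | step 6 | aldehyde from dioxolane hydrolysis of F1 | CC(C)[C@]1(O)CC[C@](C)(CC=O)[C@H]1[C@@H](O)[C@H](OCOC)C(C)=C
F3 | step 6 | diene from methylenation of F2 | CC(C)[C@]1(O)CC[C@](C)(CC=C)[C@H]1[C@@H](O)[C@H](OCOC)C(C)=C
F4 | step 6 | (1R,4R,5S,6R,7R)-7-(methoxymethoxy)dauc-8-ene-4,6-diol | CC(C)[C@]1(O)CC[C@]2(C)CC=C(C)[C@@H](OCOC)[C@H](O)[C@H]21
F5 | step 1 | 1-(1,3-dioxolan-2-ylmethyl)-3-ethoxycyclopent-2-en-1-ol | CCOC1=CC(O)(CC2OCCO2)CC1
F6 | step 1 | 3-(1,3-dioxolan-2-ylmethyl)cyclopent-2-en-1-one | O=C1C=C(CC2OCCO2)CC1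
F7 | step 1 | dimethylaluminium (3R)-3-(1,3-dioxolan-2-ylmethyl)-3-methylcyclopent-1-en-1-olate | C[Al](C)OC1=C[C@@](C)(CC2OCCO2)CC1
F8 | step 7 | (1R,4R,5S,6R)-4-hydroxy-6-[(triethylsilyl)oxy]dauc-8-en-7-one | CC(C)[C@]1(O)CC[C@]2(C)CC=C(C)C(=O)[C@H](O[Si](CC)(CC)CC)[C@H]21
F9 | step 7 | (1R,4R,5S,6R,7R)-6-[(triethylsilyl)oxy]dauc-8-ene-4,7-diol | CC(C)[C@]1(O)CC[C@]2(C)CC=C(C)[C@@H](O)[C@H](O[Si](CC)(CC)CC)[C@H]21
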